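Decide before the next run whether the second substrate charge should change.

starting material 0.053 M; second substrate 0.500 equiv; enzyme 0.01 mol%

    complex A → enzyme + target (k1 = 220 s⁻¹)
    complex A + complex A ⇌ resting dimer (K2 = 5.3 × 10⁵ M⁻¹, k2 = 14000 M⁻¹ s⁻¹)
    complex B → enzyme + second product (k3 = 1400 s⁻¹)
    second substrate + enzyme ⇌ complex B (K4 = 14 M⁻¹, k4 = 8.8 × 10⁵ M⁻¹ s⁻¹)
    starting material + enzyme ⇌ complex A (K5 = 30 M⁻¹, k5 = 2.6 × 10⁶ M⁻¹ s⁻¹)

- the form that holds most of the catalyst when 30% of the starting material are converted (resting dimer / enzyme / complex A / complex B)
- its share of the catalyst then
- apparent order in second substrate when 30% of the starting material are converted (percent change of the rate of making target for one percent more second substrate charged)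

We follow one catalyst. As complex A it falls back at 86700 s⁻¹ and goes on at 220 s⁻¹, so it falls back far more often than it goes on. As complex B it falls back at 62900 s⁻¹ and goes on at 1400 s⁻¹, and again falling back wins. So we take both complexes as balanced against enzyme.

At the charge, complex A stands to enzyme as 1.59 and complex B as 0.37, which is smaller. We therefore expect an apparent order in second substrate a little below zero, and we plan to leave the charge as it is.

The other fork leads into the resting dimer. The dimer's life, the mean time one resting dimer stands before it splits into two complex A, is 37.9 s. The look at 30% conversion comes at 38.3 s, about the same time. So we do not trust a balanced dimer share, and our reckoning stops there.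

The forecast names the resting dimer at 42%, within 40% to 44.5%, and an order of −0.01, within −0.035 to 0.015. It holds that “the dimer is not fully equilibrated”.

In the flask at 38.3 s, the resting dimer, the resting state, holds 42.3% of the catalyst. Complex A holds 28.6%, enzyme 25.8% and complex B 3.31%. The order is −0.012, so we leave the second substrate charge alone. The dimer's life of 37.9 s is about the time to the look, so a resting dimer formed early has had about one life in which to split. That return is part of the rate at 30% conversion: the run without the way back from resting dimer to two complex A gives 0.604 of the actual rate. That way back is also a part of why the apparent order in enzyme at 30% conversion stands at 0.76, where the same run gives 1.0.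

The rate constants belong to no real substance; the result is computed.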